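**Retrosynthetic overview**

1. The 2-oxo-2H-pyran-6-carboxylic acid ring is made last: a 3,4,5-trihydroxybenzyl (pyrogallol) ring is cleaved with O2 (two new C–O bonds) and the resulting 2-hydroxymuconic acid closes to the pyranone through a lactone C–O bond.
2. The pyrogallol lignan comes from its tri-O-benzyl ether, which comes from trans-selective α-benzylation of (R)-β-(3,4-dimethoxybenzyl)-γ-butyrolactone with 3,4,5-tris(benzyloxy)benzyl bromide (sets C3).
3. The (R)-lactone comes from benzylic deoxygenation of a β-(aryl-hydroxymethyl)-γ-butyrolactone, made by L-proline cross-aldol of methyl 4-oxobutanoate with 3,4-dimethoxybenzaldehyde, NaBH4 reduction and lactonisation (sets C4).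
4. Ring order: butyrolactone first (step 1), pyranone last (step 5); both benzene rings are bought.

Assumption: 3,4,5-tris(benzyloxy)benzyl bromide is bought as a catalogue reagent (otherwise one PBr3 step from the stocked alcohol).

**Route**

Step 1
Reactants: 1 methyl 4-oxobutanoate; 2 3,4-dimethoxybenzaldehyde
Product: 5 (4R)-4-[(R)-(3,4-dimethoxyphenyl)(hydroxy)methyl]oxolan-2-one, via aldol aldehyde 3 (not isolated), via diol ester 4 (not isolated)
Conditions: L-proline (20 mol%), DMF, 4 °C, 1 (2 equiv) added over 24 h, 48 h in all; then MeOH, NaBH4, −20 → 0 °C; 1 M HCl work-up, rt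
Reagents that add atoms: none
Why: Proline-catalysed direct cross-aldol (List–MacMillan enamine catalysis): the E-enamine of 1 adds to the re face of non-enolisable 2 in the acid-organised chair transition state, setting the α-carbon as S (it becomes C4 (R) of the lactone after the CIP priority change) and the carbinol as R; NaBH4 reduces the aldehyde before it can epimerise, and the primary alcohol closes onto the methyl ester.

Step 2
Reactants: 5 (4R)-4-[(R)-(3,4-dimethoxyphenyl)(hydroxy)methyl]oxolan-2-one
Product: 6 (4R)-4-[(3,4-dimethoxyphenyl)methyl]oxolan-2-one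
Conditions: H2 (1 atm), 10% Pd/C, HClO4 (cat.), AcOH, rt
Reagents that add atoms: none
Why: Acid-assisted benzylic hydrogenolysis cuts the C–OH bond next to the electron-rich ring, while C4 is neither benzylic nor enolisable and keeps its configuration (descriptor stays R).

Step 3
Reactants: 6 (4R)-4-[(3,4-dimethoxyphenyl)methyl]oxolan-2-one; 7 3,4,5-tris(benzyloxy)benzyl bromide
Product: 9 (3R,4R)-4-[(3,4-dimethoxyphenyl)methyl]-3-{[3,4,5-tris(benzyloxy)phenyl]methyl}oxolan-2-one, via lithium enolate 8 (not isolated)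
Conditions: LiN(SiMe3)2 (1.1 equiv), THF, −78 °C, 45 min; then 7 (1.1 equiv), DMPU (2 equiv), −78 → −40 °C
Reagents that add atoms: none
Why: Lactone enolate alkylation (SN2): the bromide approaches the enolate face anti to the C4 benzyl group, giving the trans (3R,4R) lactone, as is standard for dibenzylbutyrolactone lignans (dr usually above 20:1).

Step 4
Reactants: 9 (3R,4R)-4-[(3,4-dimethoxyphenyl)methyl]-3-{[3,4,5-tris(benzyloxy)phenyl]methyl}oxolan-2-one
Product: 10 (3R,4R)-4-[(3,4-dimethoxyphenyl)methyl]-3-[(3,4,5-trihydroxyphenyl)methyl]oxolan-2-one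
Conditions: H2 (1 atm), 10% Pd/C, EtOAc–MeOH 1:1, rt; filtered under argon and used at once
Reagents that add atoms: none
Why: Hydrogenolysis of the three aryl benzyl ethers on Pd/C leaves the lactone, the methyl ethers and both stereocentres untouched, since no benzylic C–O bond remains on the skeleton.

Step 5
Reactants: 10 (3R,4R)-4-[(3,4-dimethoxyphenyl)methyl]-3-[(3,4,5-trihydroxyphenyl)methyl]oxolan-2-one
Product: 13 4-{[(3R,4R)-4-[(3,4-dimethoxyphenyl)methyl]-2-oxooxolan-3-yl]methyl}-2-oxo-2H-pyran-6-carboxylic acid, via muconic anhydride 11 (not isolated), via 2-hydroxymuconic acid 12 (not isolated)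
Conditions: Fe(NO3)3·9H2O (10 mol%), tris(2-pyridylmethyl)amine (TPA, 11 mol%), 2,6-lutidine (2.2 equiv), O2 (1 atm), MeCN–H2O 9:1, 25 °C, 10 added over 4 h; then 2 M HCl to pH 1, 40 °C, 2 h
Reagents that add atoms: dioxygen (O=O); water (O)
Why: Proposed new method: the TPA complex of trivalent iron binds the pyrogallol of 10 as a bidentate catecholate through two neighbouring oxygens, the semiquinonate–divalent-iron character of this chelate lets O2 add at ring carbon, and a Criegee-type acyl shift inserts one oxygen into the C–C bond between two oxygenated carbons to give anhydride 11, which iron-bound hydroxide or water opens to 12; cleavage on either side of the central C–OH gives the same 12 because the ring is symmetric, and acid then closes the enol (through its 2-oxo tautomer) onto the far carboxyl to form the pyranone C–O bond with loss of water (net: 10 + O2 → 13 + H2O), with no stereocentre touched; the closest known reactions are intradiol cleavage of catechols to cis,cis-muconic acids by [Fe(TPA)(catecholate)]+ complexes under O2, the enzymatic ring cleavage of gallate to 2-pyrone-4,6-dicarboxylic acid, and the acid cyclisation of oxalocrotonic acid to 2-pyrone-6-carboxylic acid, and what is new is the 5-alkylpyrogallol substrate and the direct aerobic pyrogallol-to-pyranone-acid conversion.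

**Compound list**

1 | methyl 4-oxobutanoate | COC(=O)CCC=O | starting material
2 | 3,4-dimethoxybenzaldehyde | COc1ccc(C=O)cc1OC | starting material
3 | methyl (3S,4R)-4-(3,4-dimethoxyphenyl)-3-formyl-4-hydroxybutanoate | O=C[C@@H](CC(=O)OC)[C@@H](O)c1ccc(OC)c(OC)c1 | intermediate
4 | methyl (3R,4R)-4-(3,4-dimethoxyphenyl)-4-hydroxy-3-(hydroxymethyl)butanoate | OC[C@@H](CC(=O)OC)[C@@H](O)c1ccc(OC)c(OC)c1 | intermediate
5 | (4R)-4-[(R)-(3,4-dimethoxyphenyl)(hydroxy)methyl]oxolan-2-one | COc1ccc([C@H](O)[C@H]2COC(=O)C2)cc1OC | intermediate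
6 | (4R)-4-[(3,4-dimethoxyphenyl)methyl]oxolan-2-one | COc1ccc(C[C@H]2COC(=O)C2)cc1OC | intermediate
7 | 3,4,5-tris(benzyloxy)benzyl bromide | BrCc1cc(OCc2ccccc2)c(OCc2ccccc2)c(OCc2ccccc2)c1 | starting material
8 | lithium (4R)-4-[(3,4-dimethoxyphenyl)methyl]-4,5-dihydrofuran-2-olate | [Li+].COc1ccc(C[C@H]2COC([O-])=C2)cc1OC | intermediate
9 | (3R,4R)-4-[(3,4-dimethoxyphenyl)methyl]-3-{[3,4,5-tris(benzyloxy)phenyl]methyl}oxolan-2-one | COc1ccc(C[C@H]2COC(=O)[C@@H]2Cc2cc(OCc3ccccc3)c(OCc3ccccc3)c(OCc3ccccc3)c2)cc1OC | intermediate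
10 | (3R,4R)-4-[(3,4-dimethoxyphenyl)methyl]-3-[(3,4,5-trihydroxyphenyl)methyl]oxolan-2-one | COc1ccc(C[C@H]2COC(=O)[C@@H]2Cc2cc(O)c(O)c(O)c2)cc1OC | intermediate
11 | 3-hydroxy-5-{[(3R,4R)-4-[(3,4-dimethoxyphenyl)methyl]-2-oxooxolan-3-yl]methyl}oxepine-2,7-dione | COc1ccc(C[C@H]2COC(=O)[C@@H]2CC2=CC(=O)OC(=O)C(O)=C2)cc1OC | intermediate
12 | (2E,4Z)-4-{[(3R,4R)-4-[(3,4-dimethoxyphenyl)methyl]-2-oxooxolan-3-yl]methyl}-2-hydroxyhexa-2,4-dienedioic acid | COc1ccc(C[C@H]2COC(=O)[C@@H]2C/C(=C/C(=O)O)/C=C(/O)C(=O)O)cc1OC | intermediate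
13 | 4-{[(3R,4R)-4-[(3,4-dimethoxyphenyl)methyl]-2-oxooxolan-3-yl]methyl}-2-oxo-2H-pyran-6-carboxylic acid | COc1ccc(C[C@H]2COC(=O)[C@@H]2Cc2cc(C(=O)O)oc(=O)c2)cc1OC | target

**Step count and risks**

Total steps: 5. Longest linear sequence: 5 (1 and 2 → 5 → 6 → 9 → 10 → 13).

The three steps most likely to fail:

Step 5 (the proposed new method). The main dangers are escape of free hydroxy-o-quinone, which dimerises to benzotropolones, and binding of the α-keto-acid product to iron, which stalls turnover. Slow addition of 10 and a higher iron loading are the first adjustments. The fallback uses only known reaction types and brings the pyranone in preformed; it sets out from 6 and comes back at 13. Diethyl oxalate and ethyl 3-methylbut-2-enoate are condensed with KOEt in Et2O (vinylogous Claisen at the γ-methyl) to give diethyl 2-hydroxy-4-methylhexa-2,4-dienedioate F1. F1 is cyclised with p-TsOH in hot toluene, with loss of ethanol, to ethyl 4-methyl-2-oxo-2H-pyran-6-carboxylate F2. Wohl–Ziegler bromination (NBS, cat. AIBN, PhCF3, 80 °C) gives ethyl 4-(bromomethyl)-2-oxo-2H-pyran-6-carboxylate F3. Enolate 8, made from 6 and LiN(SiMe3)2 in THF at −78 °C, is alkylated with F3 at −78 °C, anti to the C4 benzyl group, to give ethyl 4-{[(3R,4R)-4-[(3,4-dimethoxyphenyl)methyl]-2-oxooxolan-3-yl]methyl}-2-oxo-2H-pyran-6-carboxylate F4. Hydrolysis with 6 M HCl–dioxane at 60 °C, in which the lactone and pyranone survive or re-close, gives 13.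

Step 1 (proline cross-aldol with an electron-rich acceptor). Conversion may be slow, 1 may self-condense, and the α-centre of 3 may erode before reduction. Compound 6 is the known dextrorotatory arctigenin intermediate, so ee and sense are checked there by rotation and chiral HPLC. The fallback sets out from 2 and comes back at 6. Stobbe condensation of 2 with dimethyl succinate (NaOMe, MeOH, reflux) gives (E)-4-(3,4-dimethoxyphenyl)-3-(methoxycarbonyl)but-3-enoic acid F5. Asymmetric hydrogenation with [Rh(cod)((S,S)-Et-DuPhos)]BF4 (1 mol%), H2 (5 atm), MeOH gives (3R)-4-(3,4-dimethoxyphenyl)-3-(methoxycarbonyl)butanoic acid F6; the ligand hand is chosen from memory of β-aryl itaconate half-ester precedent and is confirmed at 6. Reduction of the ester of its potassium salt with Ca(BH4)2 (CaCl2, NaBH4, EtOH) and acid work-up gives 6.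

Step 3 (alkylation with a bulky, electron-rich benzyl bromide). Dialkylation, incomplete conversion or poor bromide quality are the likely problems. The fallback replaces alkylation by aldol addition and deoxygenation; it sets out from 6 and comes back at 10. Enolate 8 is added to 3,4,5-tris(benzyloxy)benzaldehyde (THF, −78 °C) to give (3S,4R)-4-[(3,4-dimethoxyphenyl)methyl]-3-{hydroxy[3,4,5-tris(benzyloxy)phenyl]methyl}oxolan-2-one F7, trans on the ring and a mixture at the carbinol. H2, Pd/C, AcOH–EtOAc then cleaves the three benzyl ethers and the now p-hydroxybenzylic C–OH bond in one operation to give 10.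

**Further compounds**

F1 | step 5 | diethyl 2-hydroxy-4-methylhexa-2,4-dienedioate | CCOC(=O)C(O)=CC(C)=CC(=O)OCC
F2 | step 5 | ethyl 4-methyl-2-oxo-2H-pyran-6-carboxylate | CCOC(=O)c1cc(C)cc(=O)o1
F3 | step 5 | ethyl 4-(bromomethyl)-2-oxo-2H-pyran-6-carboxylate | CCOC(=O)c1cc(CBr)cc(=O)o1
F4 | step 5 | ethyl 4-{[(3R,4R)-4-[(3,4-dimethoxyphenyl)methyl]-2-oxooxolan-3-yl]methyl}-2-oxo-2H-pyran-6-carboxylate | COc1ccc(C[C@H]2COC(=O)[C@@H]2Cc2cc(C(=O)OCC)oc(=O)c2)cc1OC
F5 | step 1 | (E)-4-(3,4-dimethoxyphenyl)-3-(methoxycarbonyl)but-3-enoic acid | COC(=O)/C(CC(=O)O)=C/c1ccc(OC)c(OC)c1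
F6 | step 1 | (3R)-4-(3,4-dimethoxyphenyl)-3-(methoxycarbonyl)butanoic acid | COc1ccc(C[C@H](CC(=O)O)C(=O)OC)cc1OC
F7 | step 3 | (3S,4R)-4-[(3,4-dimethoxyphenyl)methyl]-3-{hydroxy[3,4,5-tris(benzyloxy)phenyl]methyl}oxolan-2-one | COc1ccc(C[C@H]2COC(=O)[C@@H]2C(O)c2cc(OCc3ccccc3)c(OCc3ccccc3)c(OCc3ccccc3)c2)cc1OC
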